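**No constants.** You cannot integrate this flask: not one rate constant is given. But dawn has the same charge, and its readings hold more than a curve.

| flask | substrate | reagent | remark | time |
|---|---|---|---|---|
| dawn | 0.40 M | 1.6 M | the very flask that is asked about, followed so far |  |
| spring | 0.80 M | 1.6 M | run made earlier |  |
| flask | 0.40 M | 1.60 M |  | 6.0 d |

- dawn (time / h: target / %, substrate / %): 1.00: 34.7, 59.2; 2.00: 46.8, 43.6; 4.00: 53.8, 29.3; 8.00: 46.4, 21.7; 15.0: 36.8, 16.7; 30.0: 25.4, 9.4
- spring (time / d: target / %, substrate / %): 0.0417: 32.7, 59.9; 0.0833: 39.3, 42.6; 0.208: 38.0, 22.6; 0.500: 25.4, 14.0; 1.04: 16.1, 8.0; 2.50: 7.3, 5.3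

(scatter of a reading: 1 percentage point)

* the moment within 6.0 d at which there is most target
* the amount of target, in percent of the substrate charged, at that time

- percent here means substrate units held: one side product counts as two
- what is said of by-product includes crystals
- crystals is a solid; its amount is given per volume of the solution
- steps under discussion: substrate + reagent <-> target + by-product; crystals <-> by-product; substrate + target -> side product

**Reagent used.** Each target took one reagent, and a side product, counted as two, holds one target. So by 8.00 h dawn has used 0.249 M of reagent.

**First quotient.** At that reading, target over substrate, per molar of reagent left, is 1.58 M⁻¹. A steady quotient would mean quasi-equilibrium in the exchange. At 4.00 h dawn's ratio is 1.84, while that quotient allows 2.14, so I take the exchange as still feeding target.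

**My number.** Target reads 46.8% at 2.00 h and 46.4% at 8.00 h, nearly level on either side of a doubling. I commit to a peak near 0.17 d, at about 53.8%, with scatter 1 percentage point.

**Weak link.** One reading carried that quotient. At 0.500 d spring has used 0.446 M, 1.79 times dawn's amount, yet gives 1.57 M⁻¹. Their mean, a reading with its scatter, is my exchange quotient, 1.58 M⁻¹.

**The forecast.** It says 0.18 d and 54.5%, close to mine: “Even if crystals appeared late, little substrate remains, so no second, higher maximum is expected.”

**The flask.** It peaks at 0.158 d with 51.7%.

    substrate + reagent ⇌ target + by-product (K = 0.120, k = 1.10 × 10⁻⁴ M⁻¹ s⁻¹)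
    crystals ⇌ by-product, rate k2*(cs2 - [by-product]) while solid is left; crystals form when [by-product] > cs2 (solubility = 0.0770 M, k = 8.70 × 10⁻⁴ s⁻¹)
    substrate + target → side product (k = 9.50 × 10⁻⁵ M⁻¹ s⁻¹)

**Quotient reused.** At 6.00 d the flask keeps 87% of its reagent, so the quotient gives a ratio of 2.20, and the flask shows 2.18. The neighbour, charged with 0.16 M of substrate, peaks higher, at 61.9%. At 6.00 d it keeps 95% of its reagent and 0.0106 M of crystals. There the quotient gives 2.39, and the neighbour shows 2.37.

Readings and results were computed with constants of no real substance; the scatter is artificial.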